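**The problem**

Target 18 is a flavonol, 3,5-dihydroxy-2-(3-hydroxy-4-methoxyphenyl)-7-methoxy-6,8-diprenyl-chromen-4-one. It has no stereocentre, so the difficulty lies in the substitution pattern and in functional-group tolerance. Ring A is fully substituted: a free hydroxyl at C5 peri to the C4 carbonyl, 3-methylbut-2-enyl groups at C6 and C8, a methoxy group at C7, and the pyranone fused at C4a/C8a. Ring B is an isovanillin unit (3'-OH, 4'-OMe), and ring C must carry an oxygen at C3. The two prenyl alkenes are electron-rich trisubstituted olefins that will not survive halogens, peracids or dioxiranes, and strong acid cyclises a prenyl group onto a neighbouring phenol. This excludes the halogen-based flavonol syntheses and electrophilic C3 hydroxylation of a preformed flavone. A 2'-hydroxychalcone with an oxygen at the position that becomes C5 is diverted to the aurone under alkaline peroxide, so the direct oxidative chalcone cyclisation is unreliable here. Two features turn this into an opportunity. The C5 oxygen makes the five-membered aurone the easy isomer to prepare, and the 4'-methoxy group, para to C1', stabilises positive charge on the benzylic carbon that becomes C2, so an aurone epoxide can be opened there and expanded to ring C. Ring A is also symmetric about the C7–C4a axis (oxygen at C5 and C8a, prenyl at C6 and C8), so it can come from a C2v-symmetric arene in which either oxygen may become O1.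

**Retrosynthesis**

18 from 17. The two acetal C–O bonds of the methoxymethyl (MOM) ethers at C5 and C3' are cut last. The phenols must be masked through organolithium, aldol and alkaline peroxide chemistry. Benzyl ethers would need hydrogenolysis, which reduces the prenyl groups, and aryl silyl ethers do not survive alkaline peroxide. The forward step needs only dilute acid, mild enough to leave the prenyl groups alone.

17 from 15. Bond O1–C2 of ring C is cut and the C3 oxygen is removed. In aurone 15 the ring oxygen is attached to the carbon that becomes C3, and the future C2 is the exocyclic benzylidene carbon. Compared with hydroxylating a flavone at C3 or with halogen-based ring expansions, this cut needs only a nucleophilic oxidant, which the prenyl alkenes ignore. It also replaces the six-membered ring by the five-membered isomer that this substitution pattern favours. The forward reaction must epoxidise only the enone (spiro-epoxide 16), open the oxirane at the benzylic carbon, and reclose through the phenol oxygen to the six-membered ring.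

15 from 12 and 14. The exocyclic C=C bond is cut by a retro-aldol condensation. This is the convergent cut: it divides the molecule into the ring A coumaranone 12 and the ring B aldehyde 14. Only 12 can enolise, and the Z alkene is the thermodynamic isomer, so the forward step needs no special control.

14 from 13. The MOM ether is removed to reveal isovanillin 13, a commercial compound that already has the 3-hydroxy-4-methoxy pattern of ring B.

12 from 10, and 10 from 7 and 8. The O–CH2 bond of the furanone is cut to give chloroketone 10 (through monophenol 11), then the aryl–carbonyl bond to give arene 7 and Weinreb amide 8. Acid-mediated acylation of a free resorcinol would endanger the prenyl groups. Arene 7 instead has a single ring hydrogen between two MOM ethers, the best site for directed lithiation (aryllithium 9), and the MOM groups double as protection. Because 7 is symmetric, it does not matter which oxygen closes the furanone. The forward sequence must lithiate the ring carbon and not a prenyl CH2, and must release only one of two equivalent phenols.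

7 from 6, and 6 from 4. The two MOM ethers are removed to give resorcinol 6. The ring hydrogen of 6 is then traced back to an ester carbon in 4, through acid 5 (decarboxylation in the forward direction). The ester is a traceless blocking group: it occupies the position between the two hydroxyls, which would otherwise compete in the prenylation.

4 from 3, and 3 from 1 and 2. The O–methyl bond at the future C7 oxygen is cut to give triol 3, then both aryl–CH2 bonds to give commercial ester 1 and prenyl bromide 2. With one nuclear position blocked, C-alkylation of the phloroglucinol anion can only place the prenyl groups at the two carbons flanking the future C7 oxygen. The forward reactions must stop at dialkylation and must methylate the one hydroxyl that is not hydrogen-bonded to the ester.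

**Roads not taken**

Alternative 1: The cut runs through C4a–C5 of ring A and O1–C2 of ring C, unrolling rings A and C into the open-chain keto ester A2, methyl (2E)-3-methoxy-8-(methoxymethoxy)-9-[4-methoxy-3-(methoxymethoxy)phenyl]-2,4-bis(3-methylbut-2-en-1-yl)-5,7,9-trioxonon-2-enoate. In A2 the C7 methoxy is an enol ether and both prenyl groups already sit on the chain. In the forward direction Mg(OMe)2 in methanol would drive a Claisen attack of the C4a carbanion on the ester to close ring A, and acetic acid would then condense the new phenol with the aryl ketone to give the 3-O-protected 5-hydroxyflavone A1.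
- Merits: two rings form in one flask, the ring A pattern is fixed by the chain so no statistical diprenylation of an arene is needed, and the C3 oxygen is present from the start, so no oxidation is run beside the prenyl groups. In these respects it is better than the chosen plan, whose steps 1 and 2 depend on site selectivity on a crowded phenol.
- Weak points: A2 is a long, sensitive chain with four carbonyl-level carbons, two allylic branches and an enol ether of defined geometry. The α-alkoxy-1,3-diketone segment invites retro-Claisen cleavage by methoxide. Aldol closure and O-acylation to pyranones compete with the desired Claisen mode.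
- Comparison: the chosen plan answers with commercial aromatic starting materials, a ring A that is ready after three classical steps, and intermediates that are stable and isolable.

Alternative 2: Ring A is cut at C8a–C8, C7–C6 and C8a–C4a into cyclobutenone A4, 3-(methoxymethoxy)-2-(3-methylbut-2-en-1-yl)cyclobut-2-en-1-one, and alkoxyalkyne A5, 1-methoxy-5-methylhex-4-en-1-yne. Heating in toluene would open A4 to a vinylketene, which adds A5 in a [2+2] manner. A second four-electron ring opening, a six-electron closure and tautomerisation would give phenol A3 as one regioisomer (Danheiser benzannulation).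
- Merits: the hexasubstituted ring comes out with three differentiated oxygens (free OH, MOM ether, methyl ether) and both prenyl groups in defined positions. The chosen plan cannot match this differentiation; it must methylate one of three hydroxyls (step 2) and unmask one of two equivalent MOM ethers (step 6).
- Weak points: neither A4 nor A5 is commercial and each needs several steps. A5 is a labile ynol ether. A3 is only a ring A building block at the stage of compounds 6 and 7 of the chosen route, so ring C and the C3 oxygen still have to be built afterwards.
- Comparison: the target's ring A is symmetric, so the regiochemical power of the annulation is not needed. The chosen plan reaches the equivalent intermediate 7 in four steps from compound 1.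

Alternative 3: Ring C is cut at C4a–C4, C4–C3 and O1–C2 into iodoresorcinol A7 (2-iodo-5-methoxy-4,6-bis(3-methylbut-2-en-1-yl)benzene-1,3-diol), carbon monoxide and arylalkyne A8 (4-ethynyl-1-methoxy-2-(methoxymethoxy)benzene). With PdCl2(PPh3)2 (divalent palladium, reduced in the flask to zerovalent palladium), Et2NH and CO, oxidative addition, CO insertion, alkynylation and conjugate closure would give flavone A6.
- Merits: this is the most convergent way to the flavone skeleton. A7 is one iodination away from compound 6, A8 is two steps from compound 13, and three bonds form in one step. It reaches the flavone skeleton in fewer steps than the chosen plan needs to reach aurone 15.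
- Weak points: A6 has no oxygen at C3. Introducing it late, beside two prenyl alkenes and a free C5 hydroxyl, excludes dioxiranes and peracids and forces a protection, C3 metalation, borylation and oxidation sequence, which uses up the steps saved. In addition, the aryl iodide in A7 is flanked by two hydroxyls and is electron-rich, so oxidative addition will be slow. Five-membered closure to an aurone competes in carbonylative cyclisations of hindered phenols, and iodinating compound 6 beside its prenyl groups is itself uncertain.
- Comparison: the chosen plan is longer up to the ring-forming step, but it delivers the C3 hydroxyl in that same step with an oxidant the prenyl groups tolerate.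

Key step: step 9

Assumption: the non-isolated epoxide 16 and the fallback chlorohydrin F1 are racemic. 16 is drawn as the diastereomer expected from the Z alkene (aryl group cis to the furanone ring oxygen). Its configuration is erased in the same step and has no bearing on the outcome.

**Route**

Step 1
Reactants: 1 methyl 2,4,6-trihydroxybenzoate; 2 prenyl bromide (1-bromo-3-methylbut-2-ene)
Product: 3 methyl 2,4,6-trihydroxy-3,5-bis(3-methylbut-2-en-1-yl)benzoate
Conditions: 2 (2.1 equiv), NaOMe (2.2 equiv), MeOH, 0 °C → rt
Reagents that add atoms: none
Why: C-Alkylation of a phloroglucinol-type phenoxide, the reaction type used to make 3,5-diprenylated acylphloroglucinols; the ester blocks the third nuclear position, and methoxide in methanol matches the methyl ester so it cannot be exchanged.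

Step 2
Reactants: 3 methyl 2,4,6-trihydroxy-3,5-bis(3-methylbut-2-en-1-yl)benzoate
Product: 4 methyl 2,6-dihydroxy-4-methoxy-3,5-bis(3-methylbut-2-en-1-yl)benzoate
Conditions: Me2SO4 (1.0 equiv), K2CO3, acetone, rt
Reagents that add atoms: dimethyl sulfate, COS(=O)(=O)OC
Why: Williamson O-methylation of the most acidic phenol; the C4 hydroxyl is para to the ester and the only one not hydrogen-bonded to it, so one equivalent of a hard methylating agent should take it selectively.

Step 3
Reactants: 4 methyl 2,6-dihydroxy-4-methoxy-3,5-bis(3-methylbut-2-en-1-yl)benzoate
Product: 6 5-methoxy-4,6-bis(3-methylbut-2-en-1-yl)benzene-1,3-diol, via carboxylic acid 5 (not isolated)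
Conditions: KOH, H2O/MeOH, reflux, N2; then 1 M HCl to pH 4–5, 50 °C
Reagents that add atoms: none
Why: Saponification followed by protodecarboxylation of a 2,6-dihydroxybenzoic acid, which loses CO2 readily through ipso protonation of the electron-rich ring; the blocking group leaves without trace and the prenyl groups meet only dilute acid.

Step 4
Reactants: 6 5-methoxy-4,6-bis(3-methylbut-2-en-1-yl)benzene-1,3-diol
Product: 7 3-methoxy-1,5-bis(methoxymethoxy)-2,4-bis(3-methylbut-2-en-1-yl)benzene
Conditions: NaH, MOMCl, DMF, 0 °C → rt
Reagents that add atoms: chloromethyl methyl ether, COCCl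
Why: Williamson etherification of both phenoxides; the MOM acetals are the ortho directors for the next step and base-stable phenol protection up to the end.

Step 5
Reactants: 7 3-methoxy-1,5-bis(methoxymethoxy)-2,4-bis(3-methylbut-2-en-1-yl)benzene; 8 2-chloro-N-methoxy-N-methylacetamide
Product: 10 2-chloro-1-[4-methoxy-2,6-bis(methoxymethoxy)-3,5-bis(3-methylbut-2-en-1-yl)phenyl]ethan-1-one, via aryllithium 9 (not isolated)
Conditions: n-BuLi, THF, 0 °C; then 8, −78 → 0 °C; aq. NH4Cl
Reagents that add atoms: none
Why: Directed ortho-metalation at the only ring hydrogen, which lies between two MOM ethers, followed by Weinreb ketone synthesis; the chelated tetrahedral adduct prevents over-addition and the chloride is carried through intact.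

Step 6
Reactants: 10 2-chloro-1-[4-methoxy-2,6-bis(methoxymethoxy)-3,5-bis(3-methylbut-2-en-1-yl)phenyl]ethan-1-one
Product: 12 6-methoxy-4-(methoxymethoxy)-5,7-bis(3-methylbut-2-en-1-yl)-1-benzofuran-3(2H)-one, via monophenol chloroketone 11 (not isolated)
Conditions: HCl (cat., aq.), MeOH, 0 °C → rt; then NaOAc, MeOH, 60 °C
Reagents that add atoms: none
Why: Acid-catalysed acetal exchange removes one of the two equivalent MOM groups, assisted by the neighbouring carbonyl and slowed for the second once the free phenol hydrogen-bonds to that carbonyl; acetate then promotes intramolecular Williamson O-alkylation (5-exo-tet) on the chloromethyl ketone, the standard coumaranone closure.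

Step 7
Reactants: 13 isovanillin (3-hydroxy-4-methoxybenzaldehyde)
Product: 14 4-methoxy-3-(methoxymethoxy)benzaldehyde
Conditions: MOMCl, K2CO3, acetone, rt
Reagents that add atoms: chloromethyl methyl ether, COCCl
Why: Williamson etherification of the phenol; the acetal survives the condensation and the alkaline peroxide and is removed together with the ring A acetal in the last step.

Step 8
Reactants: 12 6-methoxy-4-(methoxymethoxy)-5,7-bis(3-methylbut-2-en-1-yl)-1-benzofuran-3(2H)-one; 14 4-methoxy-3-(methoxymethoxy)benzaldehyde
Product: 15 (2Z)-6-methoxy-4-(methoxymethoxy)-2-{[4-methoxy-3-(methoxymethoxy)phenyl]methylidene}-5,7-bis(3-methylbut-2-en-1-yl)-1-benzofuran-3(2H)-one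
Conditions: KOH, MeOH, rt → 50 °C
Reagents that add atoms: none
Why: Base-mediated aldol condensation (Claisen–Schmidt type) of the coumaranone methylene with a non-enolisable aldehyde, the standard aurone synthesis; the Z alkene, with the aryl group on the side of the ring oxygen and away from the carbonyl, is the thermodynamic isomer under these equilibrating conditions.

Step 9
Reactants: 15 (2Z)-6-methoxy-4-(methoxymethoxy)-2-{[4-methoxy-3-(methoxymethoxy)phenyl]methylidene}-5,7-bis(3-methylbut-2-en-1-yl)-1-benzofuran-3(2H)-one
Product: 17 3-hydroxy-7-methoxy-5-(methoxymethoxy)-2-[4-methoxy-3-(methoxymethoxy)phenyl]-6,8-bis(3-methylbut-2-en-1-yl)-4H-chromen-4-one, via spiro-epoxide 16 (not isolated)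
Conditions: H2O2 (30% aq.), NaOH (aq.), MeOH/THF, 0 °C → rt; then Na2SO3 (aq.), 0 °C; then 1 M HCl to pH 1–2, 0 °C → rt
Reagents that add atoms: hydrogen peroxide, OO
Why: Hydroperoxide anion adds to the exocyclic enone of 15 in conjugate fashion and the enolate closes on the O–O bond (Weitz–Scheffer epoxidation) to give spiro-epoxide 16; this nucleophilic oxidant leaves the electron-rich prenyl alkenes alone. After excess peroxide is destroyed with Na2SO3, so that the later 1,2-diketone is not cleaved, acid opens the oxirane at the benzylic C–O bond, whose ionisation is supported by the para methoxy group, leaving a 2-hydroxycoumaranone hemiketal. The hemiketal opens to a 2-hydroxyaryl 1,2-diketone, and the freed phenol oxygen attacks the benzylic carbon, forming bond O1–C2 and ring C in a 6-exo-tet closure with SN1 character; tautomerisation of the chroman-3,4-dione to the aromatic 3-hydroxychromone makes the sequence irreversible. The closest known reaction type is the Auwers flavonol synthesis, where the same ring expansion is run on an aurone dibromide with alkali, together with its halogen-free counterpart, the acid-induced ring expansion of aurone epoxides. Both stereocentres of 16 are destroyed, so no stereocontrol is needed. The step needs chemoselective oxidation (secured by the nucleophilic oxidant), benzylic opening in preference to opening at the ketal carbon (secured by the 4'-methoxy group), and O-closure in preference to a 1,2-acyl shift toward a 3-aryl-4-hydroxycoumarin (favoured by a protic aqueous medium in which hemiketal opening is fast, and by the absence of Lewis acids). Solvent adducts at the benzylic carbon can re-ionise under the acid and should drain into the aromatic product.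

Step 10
Reactants: 17 3-hydroxy-7-methoxy-5-(methoxymethoxy)-2-[4-methoxy-3-(methoxymethoxy)phenyl]-6,8-bis(3-methylbut-2-en-1-yl)-4H-chromen-4-one
Product: 18 3,5-dihydroxy-2-(3-hydroxy-4-methoxyphenyl)-7-methoxy-6,8-bis(3-methylbut-2-en-1-yl)-4H-chromen-4-one
Conditions: 3 M HCl (aq.), MeOH, 40 °C
Reagents that add atoms: none
Why: Acid-catalysed acetal methanolysis of both MOM ethers; the peri acetal at C5 goes first with help from the C4 carbonyl, and dilute acid at this temperature is milder than what is needed to cyclise a prenyl group onto the neighbouring phenol.

**Compound list**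

1 | methyl 2,4,6-trihydroxybenzoate | COC(=O)c1c(O)cc(O)cc1O | starting material
2 | prenyl bromide (1-bromo-3-methylbut-2-ene) | CC(C)=CCBr | starting material
3 | methyl 2,4,6-trihydroxy-3,5-bis(3-methylbut-2-en-1-yl)benzoate | COC(=O)c1c(O)c(CC=C(C)C)c(O)c(CC=C(C)C)c1O | intermediate
4 | methyl 2,6-dihydroxy-4-methoxy-3,5-bis(3-methylbut-2-en-1-yl)benzoate | COC(=O)c1c(O)c(CC=C(C)C)c(OC)c(CC=C(C)C)c1O | intermediate
5 | 2,6-dihydroxy-4-methoxy-3,5-bis(3-methylbut-2-en-1-yl)benzoic acid | OC(=O)c1c(O)c(CC=C(C)C)c(OC)c(CC=C(C)C)c1O | intermediate (not isolated)
6 | 5-methoxy-4,6-bis(3-methylbut-2-en-1-yl)benzene-1,3-diol | COc1c(CC=C(C)C)c(O)cc(O)c1CC=C(C)C | intermediate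
7 | 3-methoxy-1,5-bis(methoxymethoxy)-2,4-bis(3-methylbut-2-en-1-yl)benzene | COCOc1cc(OCOC)c(CC=C(C)C)c(OC)c1CC=C(C)C | intermediate
8 | 2-chloro-N-methoxy-N-methylacetamide | CON(C)C(=O)CCl | starting material
9 | [4-methoxy-2,6-bis(methoxymethoxy)-3,5-bis(3-methylbut-2-en-1-yl)phenyl]lithium | [Li]c1c(OCOC)c(CC=C(C)C)c(OC)c(CC=C(C)C)c1OCOC | intermediate (not isolated)
10 | 2-chloro-1-[4-methoxy-2,6-bis(methoxymethoxy)-3,5-bis(3-methylbut-2-en-1-yl)phenyl]ethan-1-one | ClCC(=O)c1c(OCOC)c(CC=C(C)C)c(OC)c(CC=C(C)C)c1OCOC | intermediate
11 | 2-chloro-1-[2-hydroxy-4-methoxy-6-(methoxymethoxy)-3,5-bis(3-methylbut-2-en-1-yl)phenyl]ethan-1-one | ClCC(=O)c1c(O)c(CC=C(C)C)c(OC)c(CC=C(C)C)c1OCOC | intermediate (not isolated)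
12 | 6-methoxy-4-(methoxymethoxy)-5,7-bis(3-methylbut-2-en-1-yl)-1-benzofuran-3(2H)-one | COCOc1c(CC=C(C)C)c(OC)c(CC=C(C)C)c2OCC(=O)c12 | intermediate
13 | isovanillin (3-hydroxy-4-methoxybenzaldehyde) | COc1ccc(C=O)cc1O | starting material
14 | 4-methoxy-3-(methoxymethoxy)benzaldehyde | COCOc1cc(C=O)ccc1OC | intermediate
15 | (2Z)-6-methoxy-4-(methoxymethoxy)-2-{[4-methoxy-3-(methoxymethoxy)phenyl]methylidene}-5,7-bis(3-methylbut-2-en-1-yl)-1-benzofuran-3(2H)-one | COCOc1c(CC=C(C)C)c(OC)c(CC=C(C)C)c2c1C(=O)/C(=C/c1ccc(OC)c(OCOC)c1)O2 | intermediate
16 | 6-methoxy-4-(methoxymethoxy)-3'-[4-methoxy-3-(methoxymethoxy)phenyl]-5,7-bis(3-methylbut-2-en-1-yl)-3H-spiro[1-benzofuran-2,2'-oxiran]-3-one (racemic, one enantiomer drawn; aryl group cis to the furanone ring oxygen on the oxirane) | O=C1c2c(OCOC)c(CC=C(C)C)c(OC)c(CC=C(C)C)c2O[C@]13O[C@H]3c1ccc(OC)c(OCOC)c1 | intermediate (not isolated)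
17 | 3-hydroxy-7-methoxy-5-(methoxymethoxy)-2-[4-methoxy-3-(methoxymethoxy)phenyl]-6,8-bis(3-methylbut-2-en-1-yl)-4H-chromen-4-one | Oc1c(-c2ccc(OC)c(OCOC)c2)oc2c(CC=C(C)C)c(OC)c(CC=C(C)C)c(OCOC)c2c1=O | intermediate
18 | 3,5-dihydroxy-2-(3-hydroxy-4-methoxyphenyl)-7-methoxy-6,8-bis(3-methylbut-2-en-1-yl)-4H-chromen-4-one | COc1ccc(-c2oc3c(CC=C(C)C)c(OC)c(CC=C(C)C)c(O)c3c(=O)c2O)cc1O | target

**Step count and risks**

Total steps: 10. Longest linear sequence: 9 steps (steps 1, 2, 3, 4, 5, 6, 8, 9, 10); step 7 is a one-step side branch.

Step 9 (key step).
- What may go wrong: once the benzylic C–O bond of 16 has ionised, a 1,2-shift of the acyl carbon or capture of the cation by solvent without reclosure may outrun attack by the phenol oxygen. The epoxidation itself may also be slow, because the enone is a vinylogous ester deactivated by three oxygen donors.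
- Fallback (sets out from 15, returns at 17): the peroxide stage is worked up at neutral pH and epoxide 16 is isolated. Pyridinium chloride in CH2Cl2 at 0 °C should open it at the benzylic carbon to the chlorohydrin 2-{chloro[4-methoxy-3-(methoxymethoxy)phenyl]methyl}-2-hydroxy-6-methoxy-4-(methoxymethoxy)-5,7-bis(3-methylbut-2-en-1-yl)-1-benzofuran-3(2H)-one F1. K2CO3 in MeOH then opens the hemiketal, and the phenoxide displaces chloride in an SN2, 6-exo-tet closure. This is the end game of the Auwers synthesis with the halogen delivered as chloride ion, so no free halogen meets the prenyl groups.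

Step 1.
- What may go wrong: over-alkylation at an already substituted ring carbon (dearomatising geminal diprenylation) and O-alkylation, because several ambident sites of the polyphenoxide compete.
- Fallback (sets out from 1, returns at 3): Friedel–Crafts prenylation with 2-methylbut-3-en-2-ol and BF3·OEt2 in dioxane at rt. This electrophilic aromatic substitution stops when no ring hydrogen is left, so it cannot dearomatise the ring. It makes no new compound.

Step 2.
- What may go wrong: incomplete site selectivity, that is methylation of a chelated hydroxyl or double methylation, because the C4 hydroxyl, though the most acidic, is flanked by two prenyl groups.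
- Fallback (sets out from 1, returns at 4): the order is reversed. Compound 1 is methylated first (Me2SO4, K2CO3, acetone) at its unhindered, non-chelated hydroxyl to methyl 2,6-dihydroxy-4-methoxybenzoate F2. F2 is then C-prenylated twice with 2 and NaOMe in MeOH at the only two free ring positions to give 4.

Step 5.
- What may go wrong: proton transfer in place of acylation. The aryllithium 9 is flanked by two ortho substituents and amide 8 has acidic α-hydrogens; deprotonation at the benzylic-allylic CH2 of a prenyl group may also compete with ring lithiation.
- Fallback (sets out from 4, returns at 12): this uses the ester carbon already in place and no organolithium. Mono-O-alkylation of 4 with methyl bromoacetate (K2CO3, acetone) should give methyl 2-hydroxy-4-methoxy-6-(2-methoxy-2-oxoethoxy)-3,5-bis(3-methylbut-2-en-1-yl)benzoate F3. MOM protection (MOMCl, NaH, DMF) gives methyl 4-methoxy-2-(2-methoxy-2-oxoethoxy)-6-(methoxymethoxy)-3,5-bis(3-methylbut-2-en-1-yl)benzoate F4. Dieckmann condensation (t-BuOK, THF) gives methyl 3-hydroxy-6-methoxy-4-(methoxymethoxy)-5,7-bis(3-methylbut-2-en-1-yl)-1-benzofuran-2-carboxylate F5. Krapcho demethoxycarbonylation (LiCl, wet DMSO, heat) then gives 12.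

Step 6.
- What may go wrong: loss of both MOM groups in place of one, because the two acetals are equivalent until the first has gone.
- Fallback (sets out from 10, returns at 12): both acetals are cleaved on purpose (HCl, MeOH, 40 °C) to 2-chloro-1-[2,6-dihydroxy-4-methoxy-3,5-bis(3-methylbut-2-en-1-yl)phenyl]ethan-1-one F6. NaOAc in MeOH closes the furanone to 4-hydroxy-6-methoxy-5,7-bis(3-methylbut-2-en-1-yl)-1-benzofuran-3(2H)-one F7. The single remaining phenol is then protected with MOMCl and i-Pr2NEt in CH2Cl2 to give 12.

**Further compounds**

F1 | step 9 | 2-{chloro[4-methoxy-3-(methoxymethoxy)phenyl]methyl}-2-hydroxy-6-methoxy-4-(methoxymethoxy)-5,7-bis(3-methylbut-2-en-1-yl)-1-benzofuran-3(2H)-one (racemic, mixture of diastereomers at the hemiketal carbon) | O=C1c2c(OCOC)c(CC=C(C)C)c(OC)c(CC=C(C)C)c2OC1(O)C(Cl)c1ccc(OC)c(OCOC)c1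
F0 | step 1 | none | none
F2 | step 2 | methyl 2,6-dihydroxy-4-methoxybenzoate | COC(=O)c1c(O)cc(OC)cc1O
F3 | step 5 | methyl 2-hydroxy-4-methoxy-6-(2-methoxy-2-oxoethoxy)-3,5-bis(3-methylbut-2-en-1-yl)benzoate | COC(=O)COc1c(CC=C(C)C)c(OC)c(CC=C(C)C)c(O)c1C(=O)OC
F4 | step 5 | methyl 4-methoxy-2-(2-methoxy-2-oxoethoxy)-6-(methoxymethoxy)-3,5-bis(3-methylbut-2-en-1-yl)benzoate | COC(=O)COc1c(CC=C(C)C)c(OC)c(CC=C(C)C)c(OCOC)c1C(=O)OC
F5 | step 5 | methyl 3-hydroxy-6-methoxy-4-(methoxymethoxy)-5,7-bis(3-methylbut-2-en-1-yl)-1-benzofuran-2-carboxylate | COC(=O)c1oc2c(CC=C(C)C)c(OC)c(CC=C(C)C)c(OCOC)c2c1O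
F6 | step 6 | 2-chloro-1-[2,6-dihydroxy-4-methoxy-3,5-bis(3-methylbut-2-en-1-yl)phenyl]ethan-1-one | ClCC(=O)c1c(O)c(CC=C(C)C)c(OC)c(CC=C(C)C)c1O
F7 | step 6 | 4-hydroxy-6-methoxy-5,7-bis(3-methylbut-2-en-1-yl)-1-benzofuran-3(2H)-one | COc1c(CC=C(C)C)c(O)c2C(=O)COc2c1CC=C(C)C
A1 | alternative 1 | 5-hydroxy-7-methoxy-3-(methoxymethoxy)-2-[4-methoxy-3-(methoxymethoxy)phenyl]-6,8-bis(3-methylbut-2-en-1-yl)-4H-chromen-4-one | COCOc1c(-c2ccc(OC)c(OCOC)c2)oc2c(CC=C(C)C)c(OC)c(CC=C(C)C)c(O)c2c1=O
A2 | alternative 1 | methyl (2E)-3-methoxy-8-(methoxymethoxy)-9-[4-methoxy-3-(methoxymethoxy)phenyl]-2,4-bis(3-methylbut-2-en-1-yl)-5,7,9-trioxonon-2-enoate (the two chain stereocentres unspecified) | COC(=O)/C(CC=C(C)C)=C(/OC)C(CC=C(C)C)C(=O)CC(=O)C(OCOC)C(=O)c1ccc(OC)c(OCOC)c1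
A3 | alternative 2 | 3-methoxy-5-(methoxymethoxy)-2,4-bis(3-methylbut-2-en-1-yl)phenol | COCOc1cc(O)c(CC=C(C)C)c(OC)c1CC=C(C)C
A4 | alternative 2 | 3-(methoxymethoxy)-2-(3-methylbut-2-en-1-yl)cyclobut-2-en-1-one | O=C1CC(OCOC)=C1CC=C(C)C
A5 | alternative 2 | 1-methoxy-5-methylhex-4-en-1-yne | COC#CCC=C(C)C
A6 | alternative 3 | 5-hydroxy-7-methoxy-2-[4-methoxy-3-(methoxymethoxy)phenyl]-6,8-bis(3-methylbut-2-en-1-yl)-4H-chromen-4-one | O=c1cc(-c2ccc(OC)c(OCOC)c2)oc2c(CC=C(C)C)c(OC)c(CC=C(C)C)c(O)c12
A7 | alternative 3 | 2-iodo-5-methoxy-4,6-bis(3-methylbut-2-en-1-yl)benzene-1,3-diol | COc1c(CC=C(C)C)c(O)c(I)c(O)c1CC=C(C)C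
A8 | alternative 3 | 4-ethynyl-1-methoxy-2-(methoxymethoxy)benzene | C#Cc1ccc(OC)c(OCOC)c1
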